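## Retrosynthetic overview

1. Drimane numbering is used (ring A: C1–C5 and C10; ring B: C5–C10; C11 = carboxyl carbon on C9; C12 = formyl carbon on C8; β = face of the C10 methyl). Target 23 ⇐ acid hydrolysis of 22 ⇐ ester build-up on 6β-alcohol 18 ⇐ enone 17 ⇐ silyl enol ether 16.
2. 16 ⇐ one intramolecular Diels–Alder reaction of the open-chain triene 15: the bonds C8–C9 and C5–C10 form together, so ring B (the cyclohexene) and ring A (the tether ring) close in the same step and C5, C9 and C10 are set.
3. Enabling feature: in ring B the oxygen on C6 is 1,4 to C9, and C9 carries both an oxygen and C11. Ring B is therefore the "para" adduct of a 2-silyloxy-diene (C5=C6(OSi)–C7=C8) and an α-oxy-acrylate (C10=C9(O)–C11). C9–O and C11 are tied into a temporary (S)-2-tert-butyl-1,3-dioxolan-4-one that fixes the alkene geometry, blocks one face and is hydrolysed at the end.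
4. 15 ⇐ B-alkyl Suzuki coupling of enol triflate 7 (from O-benzyl-L-threonine, which only passes its chirality to the acetal carbon) with dienol ether 13 (from mesityl oxide, allyltrimethylsilane and glyoxal dimethyl acetal).
5. Ring order: dioxolanone ring (step 2, temporary) → rings A and B together (step 10) → dioxolanone cleaved (step 15).

Key step: step 10

Assumption: the target is treated in the open hydroxy-acid/aldehyde form drawn; its lactol tautomer (C11 acid onto C12 aldehyde) would interconvert freely and needs no separate step.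

## Route

Step 1
Reactants: 1 O-benzyl-L-threonine
Product: 2 (2S,3R)-3-(benzyloxy)-2-hydroxybutanoic acid
Conditions: NaNO2, 1 M H2SO4, 0 °C → rt
Reagents that add atoms: water, O
Why: Diazotisation of the α-amino acid (nitrous acid hydroxy-deamination) should proceed with net retention at C2 through the transient α-lactone, so the (2S) centre is kept and the benzyl ether keeps the β-oxygen out of the next acetalisation.

Step 2
Reactants: 2 (2S,3R)-3-(benzyloxy)-2-hydroxybutanoic acid; 3 pivalaldehyde
Product: 4 (2S,5S)-5-[(1R)-1-(benzyloxy)ethyl]-2-tert-butyl-1,3-dioxolan-4-one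
Conditions: TsOH·H2O (cat.), pentane, reflux, Dean–Stark
Reagents that add atoms: none
Why: Acid-catalysed acetalisation of the α-hydroxy acid with water removal (dioxolanone formation) should give mainly the cis-2,5-disubstituted ring, so the existing C5 centre sets the new acetal carbon as (S).

Step 3
Reactants: 4 (2S,5S)-5-[(1R)-1-(benzyloxy)ethyl]-2-tert-butyl-1,3-dioxolan-4-one
Product: 5 (2S,5S)-2-tert-butyl-5-[(1R)-1-hydroxyethyl]-1,3-dioxolan-4-one
Conditions: H2 (1 atm), 10% Pd/C, EtOAc, rt
Reagents that add atoms: none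
Why: Hydrogenolysis of the benzyl ether is neutral and should leave the acylal lactone and both stereocentres untouched.

Step 4
Reactants: 5 (2S,5S)-2-tert-butyl-5-[(1R)-1-hydroxyethyl]-1,3-dioxolan-4-one
Product: 6 (2S)-5-acetyl-2-tert-butyl-1,3-dioxolan-4-one (C5 epimers and enol)
Conditions: Dess–Martin periodinane, CH2Cl2, 0 °C → rt
Reagents that add atoms: none
Why: Dess–Martin oxidation of the secondary alcohol gives the β-keto lactone; C5 becomes enolisable, but the acetal carbon, which now holds the only stereochemical information (self-regeneration of stereocentres), is not touched.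

Step 5
Reactants: 6 (2S)-5-acetyl-2-tert-butyl-1,3-dioxolan-4-one
Product: 7 1-[(2S,5E)-2-tert-butyl-4-oxo-1,3-dioxolan-5-ylidene]ethyl trifluoromethanesulfonate
Conditions: NaH, PhNTf2, THF, 0 °C → rt
Reagents that add atoms: N-phenylbis(trifluoromethanesulfonimide), O=S(=O)(N(c1ccccc1)S(=O)(=O)C(F)(F)F)C(F)(F)F
Why: O-Sulfonylation of the sodium enolate, in which Na bridges the enolate oxygen and the lactone carbonyl (U-shaped chelate), should place OTf cis to the ring carbonyl and so fix the geometry of the future C9=C10 alkene.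

Step 6
Reactants: 8 mesityl oxide; 9 allyltrimethylsilane
Product: 10 4,4-dimethylhept-6-en-2-one
Conditions: TiCl4, CH2Cl2, −78 °C; aq. work-up
Reagents that add atoms: none
Why: Hosomi–Sakurai conjugate allylation of the β,β-disubstituted enone builds the quaternary gem-dimethyl carbon (future C4) and leaves the terminal alkene for step 9.

Step 7
Reactants: 10 4,4-dimethylhept-6-en-2-one; 11 2,2-dimethoxyacetaldehyde (60 wt% in water)
Product: 12 (2E)-1,1-dimethoxy-6,6-dimethylnona-2,8-dien-4-one
Conditions: NaOH (cat.), MeOH/H2O, 0 °C → rt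
Reagents that add atoms: none
Why: Claisen–Schmidt aldol condensation with the non-enolisable aldehyde should take place at the unhindered methyl group rather than the neopentyl methylene and give the (E)-enone after dehydration.

Step 8
Reactants: 12 (2E)-1,1-dimethoxy-6,6-dimethylnona-2,8-dien-4-one
Product: 13 tert-butyl{[(2E,4Z)-1,1-dimethoxy-6,6-dimethylnona-2,4,8-trien-4-yl]oxy}dimethylsilane
Conditions: TBSOTf, Et3N, CH2Cl2, −78 → 0 °C
Reagents that add atoms: tert-butyldimethylsilyl trifluoromethanesulfonate, CC(C)(C)[Si](C)(C)OS(=O)(=O)C(F)(F)F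
Why: Soft enolisation (silyl triflate/amine) toward the only α'-methylene should give the cross-conjugated 2-silyloxy-diene with the (Z)-enol ether geometry, in which the bulky C4 group is trans to the vinyl group.

Step 9
Reactants: 13 tert-butyl{[(2E,4Z)-1,1-dimethoxy-6,6-dimethylnona-2,4,8-trien-4-yl]oxy}dimethylsilane; 7 1-[(2S,5E)-2-tert-butyl-4-oxo-1,3-dioxolan-5-ylidene]ethyl trifluoromethanesulfonate
Product: 15 (2S,5E)-2-tert-butyl-5-[(7Z,9E)-8-{[tert-butyl(dimethyl)silyl]oxy}-11,11-dimethoxy-6,6-dimethylundeca-7,9-dien-2-ylidene]-1,3-dioxolan-4-one, via B-alkyl-9-BBN borane 14 (not isolated)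
Conditions: 9-BBN, THF, 0 °C → rt; then 7, Pd(dppf)Cl2, AsPh3, Cs2CO3, DMF/H2O, rt
Reagents that add atoms: none
Why: 9-BBN should hydroborate only the monosubstituted terminal alkene, and the B-alkyl Suzuki–Miyaura coupling replaces OTf with retention of alkene geometry, so C1 ends up cis to the lactone carbonyl (C11) and the C10 methyl cis to the ring oxygen.

Step 10
Reactants: 15 (2S,5E)-2-tert-butyl-5-[(7Z,9E)-8-{[tert-butyl(dimethyl)silyl]oxy}-11,11-dimethoxy-6,6-dimethylundeca-7,9-dien-2-ylidene]-1,3-dioxolan-4-one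
Product: 16 6-[(tert-butyldimethylsilyl)oxy]-12,12-dimethoxy-5αH-8αH-drim-6-ene 9β-O/9α-C11 spiro-(2S)-2-tert-butyl-1,3-dioxolan-4-one (trans-decalin; 10β-CH3)
Conditions: toluene (0.01 M), BHT, 170 °C, sealed tube
Reagents that add atoms: none
Why: Thermal intramolecular Diels–Alder reaction (type 1, 1,3,9-decatriene) of the 2-silyloxy-diene C5=C6(OTBS)–C7=C8 with the captodative exocyclic alkene C10=C9 of the alkylidene-dioxolanone; the closest known reaction types are the Diels–Alder reactions of 5-alkylidene-2-tert-butyl-1,3-dioxolan-4-ones (carbonyl-exo, attack anti to tert-butyl) and the thermal cyclisation of 1,3,9-decatrienes to trans-decalins. Ring B is closed by the two new σ bonds C8–C9 and C5–C10 of the suprafacial [4+2] event, and ring A by the same C5–C10 bond as the six-membered tether ring (C1–C4 in a chair, the gem-dimethyl group at C4 favouring the folded conformer). C9 and C10 follow from the fixed alkene geometry (ring oxygen cis to CH3, C11 cis to C1) together with attack on the face opposite the tert-butyl group of the (S)-acetal, which should put 9-O and 10-CH3 on the β face in the absolute sense of the target. C5 is set by the transition state with the tether and the lactone carbonyl exo (ring oxygen and 10-CH3 endo), which leads to the trans ring fusion; C8 (C12 β) follows from the (E)-C7=C8 geometry and is erased in step 11. The step needs facial selectivity (secured by the tert-butyl acetal, which would otherwise clash with the C12 acetal and the silyloxy group) and exo-carbonyl selectivity (intrinsic to this dienophile class and reinforced by the chair tether); regiochemistry is forced by the tether and is also the polarity-matched mode, the nucleophilic C5 of the silyl enol ether bonding to the acrylate β-carbon C10.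

Step 11
Reactants: 16 6-[(tert-butyldimethylsilyl)oxy]-12,12-dimethoxy-5αH-8αH-drim-6-ene 9β-O/9α-C11 spiro-(2S)-2-tert-butyl-1,3-dioxolan-4-one
Product: 17 12,12-dimethoxy-6-oxo-5αH-drim-7-ene 9β-O/9α-C11 spiro-(2S)-2-tert-butyl-1,3-dioxolan-4-one
Conditions: Pd(OAc)2 (1.1 equiv), MeCN, 40 °C
Reagents that add atoms: none
Why: Saegusa–Ito oxidation: palladation of the silyl enol ether at C7 and syn β-hydride elimination of H8 should give the C7=C8 enone regiospecifically (C9 is quaternary) and remove the C8 centre.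

Step 12
Reactants: 17 12,12-dimethoxy-6-oxo-5αH-drim-7-ene 9β-O/9α-C11 spiro-(2S)-2-tert-butyl-1,3-dioxolan-4-one
Product: 18 6β-hydroxy-12,12-dimethoxy-5αH-drim-7-ene 9β-O/9α-C11 spiro-(2S)-2-tert-butyl-1,3-dioxolan-4-one
Conditions: NaBH4, CeCl3·7H2O, MeOH, −40 °C
Reagents that add atoms: none
Why: Luche 1,2-reduction of the enone; hydride should add from the α face because the β face of C6 is shielded by the axial 10-CH3 and 4β-CH3 groups, giving the axial 6β-alcohol.

Step 13
Reactants: 18 6β-hydroxy-12,12-dimethoxy-5αH-drim-7-ene 9β-O/9α-C11 spiro-(2S)-2-tert-butyl-1,3-dioxolan-4-one; 19 diethylphosphonoacetic acid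
Product: 20 6β-[(diethoxyphosphoryl)acetoxy]-12,12-dimethoxy-5αH-drim-7-ene 9β-O/9α-C11 spiro-(2S)-2-tert-butyl-1,3-dioxolan-4-one
Conditions: DCC, DMAP (cat.), CH2Cl2, 0 °C → rt
Reagents that add atoms: none
Why: Steglich-type esterification with diethylphosphonoacetic acid, which reacts through a small phosphono-ketene, suits the hindered axial alcohol and proceeds with retention at C6.

Step 14
Reactants: 20 6β-[(diethoxyphosphoryl)acetoxy]-12,12-dimethoxy-5αH-drim-7-ene 9β-O/9α-C11 spiro-(2S)-2-tert-butyl-1,3-dioxolan-4-one; 21 (2E,4E)-hexa-2,4-dienal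
Product: 22 12,12-dimethoxy-6β-[(2E,4E,6E)-octa-2,4,6-trienoyloxy]-5αH-drim-7-ene 9β-O/9α-C11 spiro-(2S)-2-tert-butyl-1,3-dioxolan-4-one
Conditions: LiCl, iPr2NEt, MeCN, rt
Reagents that add atoms: none
Why: Horner–Wadsworth–Emmons olefination under LiCl/amine conditions should form the new 2,3-alkene as (E), keep the dienal geometry and be mild enough for the acylal lactone.

Step 15
Reactants: 22 12,12-dimethoxy-6β-[(2E,4E,6E)-octa-2,4,6-trienoyloxy]-5αH-drim-7-ene 9β-O/9α-C11 spiro-(2S)-2-tert-butyl-1,3-dioxolan-4-one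
Product: 23 (5S,6R,9R,10S)-9β-hydroxy-6β-[(2E,4E,6E)-octa-2,4,6-trienoyloxy]-12-oxodrim-7-en-11-oic acid
Conditions: TFA/H2O/THF (3:1:1), rt → 40 °C
Reagents that add atoms: water, O
Why: Aqueous acid hydrolysis converts the dimethyl acetal to the aldehyde and opens the acylal at its acetal carbon (not at the hindered C11 carbonyl), freeing the tertiary alcohol and the carboxylic acid without touching C9 or the allylic ester.

## Compound list

1 | O-benzyl-L-threonine, (2S,3R)-2-amino-3-(benzyloxy)butanoic acid | C[C@@H](OCc1ccccc1)[C@H](N)C(=O)O | starting material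
2 | (2S,3R)-3-(benzyloxy)-2-hydroxybutanoic acid | C[C@@H](OCc1ccccc1)[C@H](O)C(=O)O | intermediate
3 | pivalaldehyde (2,2-dimethylpropanal) | CC(C)(C)C=O | starting material
4 | (2S,5S)-5-[(1R)-1-(benzyloxy)ethyl]-2-tert-butyl-1,3-dioxolan-4-one (cis) | C[C@@H](OCc1ccccc1)[C@@H]1O[C@H](C(C)(C)C)OC1=O | intermediate
5 | (2S,5S)-2-tert-butyl-5-[(1R)-1-hydroxyethyl]-1,3-dioxolan-4-one | C[C@@H](O)[C@@H]1O[C@H](C(C)(C)C)OC1=O | intermediate
6 | (2S)-5-acetyl-2-tert-butyl-1,3-dioxolan-4-one (C5 epimers/enol) | CC(=O)C1O[C@H](C(C)(C)C)OC1=O | intermediate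
7 | 1-[(2S,5E)-2-tert-butyl-4-oxo-1,3-dioxolan-5-ylidene]ethyl trifluoromethanesulfonate (OTf cis to ring C=O) | CC(C)(C)[C@@H]1OC(=O)/C(O1)=C(/C)OS(=O)(=O)C(F)(F)F | intermediate
8 | mesityl oxide (4-methylpent-3-en-2-one) | CC(=O)C=C(C)C | starting material
9 | allyltrimethylsilane | C=CC[Si](C)(C)C | starting material
10 | 4,4-dimethylhept-6-en-2-one | CC(=O)CC(C)(C)CC=C | intermediate
11 | 2,2-dimethoxyacetaldehyde (glyoxal dimethyl acetal) | COC(OC)C=O | starting material
12 | (2E)-1,1-dimethoxy-6,6-dimethylnona-2,8-dien-4-one | COC(OC)/C=C/C(=O)CC(C)(C)CC=C | intermediate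
13 | tert-butyl{[(2E,4Z)-1,1-dimethoxy-6,6-dimethylnona-2,4,8-trien-4-yl]oxy}dimethylsilane | COC(OC)/C=C/C(O[Si](C)(C)C(C)(C)C)=C/C(C)(C)CC=C | intermediate
14 | 9-[(5Z,7E)-6-{[tert-butyl(dimethyl)silyl]oxy}-9,9-dimethoxy-4,4-dimethylnona-5,7-dien-1-yl]-9-borabicyclo[3.3.1]nonane | COC(OC)/C=C/C(O[Si](C)(C)C(C)(C)C)=C/C(C)(C)CCCB1C2CCCC1CCC2 | intermediate
15 | (2S,5E)-2-tert-butyl-5-[(7Z,9E)-8-{[tert-butyl(dimethyl)silyl]oxy}-11,11-dimethoxy-6,6-dimethylundeca-7,9-dien-2-ylidene]-1,3-dioxolan-4-one | CC(C)(C)[C@@H]1OC(=O)/C(O1)=C(/C)CCCC(C)(C)/C=C(O[Si](C)(C)C(C)(C)C)/C=C/C(OC)OC | intermediate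
16 | Diels–Alder adduct: 6-silyloxy-drim-6-ene, 12,12-dimethoxy, 5α-H, 8α-H, 10β-CH3, C9 spiro to (2S)-2-tert-butyl-1,3-dioxolan-4-one (ring O on β face, C11=O on α face) | CC(C)(C)[Si](C)(C)OC1=C[C@H](C(OC)OC)[C@@](O3)(C(=O)O[C@H]3C(C)(C)C)[C@@]2(C)CCCC(C)(C)[C@H]12 | intermediate
17 | 6-oxo-drim-7-ene analogue of 16 (12,12-dimethoxy; same spiro-dioxolanone) | O=C1C=C(C(OC)OC)[C@@](O3)(C(=O)O[C@H]3C(C)(C)C)[C@@]2(C)CCCC(C)(C)[C@H]12 | intermediate
18 | 6β-hydroxy-drim-7-ene analogue (12,12-dimethoxy; same spiro-dioxolanone) | O[C@@H]1C=C(C(OC)OC)[C@@](O3)(C(=O)O[C@H]3C(C)(C)C)[C@@]2(C)CCCC(C)(C)[C@H]12 | intermediate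
19 | diethylphosphonoacetic acid | CCOP(=O)(CC(=O)O)OCC | starting material
20 | 6β-(diethoxyphosphoryl)acetate of 18 | CCOP(=O)(OCC)CC(=O)O[C@@H]1C=C(C(OC)OC)[C@@](O3)(C(=O)O[C@H]3C(C)(C)C)[C@@]2(C)CCCC(C)(C)[C@H]12 | intermediate
21 | (2E,4E)-hexa-2,4-dienal | C/C=C/C=C/C=O | starting material
22 | 6β-(2E,4E,6E)-octa-2,4,6-trienoate of 18 | C/C=C/C=C/C=C/C(=O)O[C@@H]1C=C(C(OC)OC)[C@@](O3)(C(=O)O[C@H]3C(C)(C)C)[C@@]2(C)CCCC(C)(C)[C@H]12 | intermediate
23 | (5S,6R,9R,10S)-9β-hydroxy-6β-[(2E,4E,6E)-octa-2,4,6-trienoyloxy]-12-oxodrim-7-en-11-oic acid | C/C=C/C=C/C=C/C(=O)O[C@@H]1C=C(C=O)[C@@](O)(C(=O)O)[C@@]2(C)CCCC(C)(C)[C@H]12 | target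

## Step count and risks

Total step count: 15. Longest linear sequence: 12 steps (steps 1–5 and 9–15).

Three steps most likely to fail:

Step 10. The tetrasubstituted dienophile must form a quaternary C10 next to the neopentyl C5, so the cycloaddition may be too slow; at the temperature needed, loss of the silyl enol ether or erosion of the exo/endo choice (ring fusion) could compete. Fallback, an anionic stepwise route in place of the thermal pericyclic one: setting out from 15, the silyl group is removed with TBAF/AcOH (THF, 0 °C) to give the enone (2S,5E)-2-tert-butyl-5-[(9E)-11,11-dimethoxy-6,6-dimethyl-8-oxoundec-9-en-2-ylidene]-1,3-dioxolan-4-one F1. Treatment with LiHMDS (THF, −78 → 0 °C) should generate the cross-conjugated lithium dienolate and trigger an intramolecular double Michael addition (C5 onto C10, then the lactone enolate C9 onto C8). Trapping the resulting C6–C7 enolate with TBSOTf brings the route back at 16.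

Step 9. The aqueous base of the Suzuki coupling may open the acylal lactone or deprotonate the γ-positions of the alkylidene (loss of alkene geometry), and transmetalation to a tetrasubstituted alkenyl-palladium may be slow. Fallback, a base-free iron-catalysed alkyl Grignard/enol triflate coupling: setting out from 13, hydroboration with 9-BBN and oxidation with NaBO3·4H2O gives (5Z,7E)-6-{[tert-butyl(dimethyl)silyl]oxy}-9,9-dimethoxy-4,4-dimethylnona-5,7-dien-1-ol F2. CBr4/PPh3 (2,6-lutidine, CH2Cl2) converts it to tert-butyl{[(2E,4Z)-9-bromo-1,1-dimethoxy-6,6-dimethylnona-2,4-dien-4-yl]oxy}dimethylsilane F3. Mg in THF gives the corresponding alkylmagnesium bromide F4, which is coupled with 7 using Fe(acac)3 (cat.) in THF/NMP at −30 °C, with retention of alkene geometry, and the route comes back at 15.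

Step 15. Acidolysis of the hindered tert-butyl acylal may be slow, and forcing conditions could begin to hydrolyse or ionise the allylic trienoate or isomerise the triene. Fallback, nucleophilic opening first and acetal hydrolysis second: setting out from 22, LiOH/H2O2 (THF/H2O, 0 °C) attacks the activated acylal carbonyl selectively and releases pivalaldehyde, giving (5S,6R,9R,10S)-9β-hydroxy-12,12-dimethoxy-6β-[(2E,4E,6E)-octa-2,4,6-trienoyloxy]drim-7-en-11-oic acid F5. PPTS in acetone/H2O at rt then unmasks the aldehyde, and the route comes back at 23.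

Further compounds
F1 | step 10 | (2S,5E)-2-tert-butyl-5-[(9E)-11,11-dimethoxy-6,6-dimethyl-8-oxoundec-9-en-2-ylidene]-1,3-dioxolan-4-one | CC(C)(C)[C@@H]1OC(=O)/C(O1)=C(/C)CCCC(C)(C)CC(=O)/C=C/C(OC)OC
F2 | step 9 | (5Z,7E)-6-{[tert-butyl(dimethyl)silyl]oxy}-9,9-dimethoxy-4,4-dimethylnona-5,7-dien-1-ol | COC(OC)/C=C/C(O[Si](C)(C)C(C)(C)C)=C/C(C)(C)CCCO
F3 | step 9 | tert-butyl{[(2E,4Z)-9-bromo-1,1-dimethoxy-6,6-dimethylnona-2,4-dien-4-yl]oxy}dimethylsilane | COC(OC)/C=C/C(O[Si](C)(C)C(C)(C)C)=C/C(C)(C)CCCBr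
F4 | step 9 | [(5Z,7E)-6-{[tert-butyl(dimethyl)silyl]oxy}-9,9-dimethoxy-4,4-dimethylnona-5,7-dien-1-yl]magnesium bromide | COC(OC)/C=C/C(O[Si](C)(C)C(C)(C)C)=C/C(C)(C)CCC[Mg]Br
F5 | step 15 | (5S,6R,9R,10S)-9β-hydroxy-12,12-dimethoxy-6β-[(2E,4E,6E)-octa-2,4,6-trienoyloxy]drim-7-en-11-oic acid | C/C=C/C=C/C=C/C(=O)O[C@@H]1C=C(C(OC)OC)[C@@](O)(C(=O)O)[C@@]2(C)CCCC(C)(C)[C@H]12
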